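**Strategy**

Ring B (C5–C10) is not cyclised directly but grown from a five-membered B-nor ketone by one-carbon radical ring expansion. In the key step, oxidation of a bicyclo[3.1.0]hexanol (C6, C7, C8) should open the cyclopropanol to the ring-enlarged C6 ketone and a tertiary C8 radical, which closes ring C by 6-endo addition to a side-chain silyl enol ether, creating the quaternary C8 methyl centre and the C13 ketone at once. The step exploits the 1,3-relationship between the oxygenated C6 and the quaternary C8 shared by rings B and C. Its precursor is a cis-hydrindane cyclopropanol bearing a 3-silyloxybut-3-enyl chain on C9. The oxabicycle is then assembled on the C13 ketone.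

Key step: step 10

Numbering used: ring A = C1–C5, C10 (gem-dimethyl on C4); ring B = C5–C10 (OAc on C6, methyls on C8 and C10); ring C = C8, C9, C11–C14 (spiro C13); cyclohexanone ring = C1′ (C=O), C2′ (CHMe), C3′ (CH–O–C13), C4′ (CHOH), C5′ (CH–C13), C6′ (CH2).

Remark: both antipodes of the chiral ligands and of the oxazaborolidine are available; the antipode that gives the drawn configuration is assumed in steps 1, 11 and 13.

**Route**

Step 1
Reactants: 1 3-methylcyclopent-2-en-1-one; 2 2-(3-chloropropyl)-2-methyl-1,3-dioxolane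
Product: 4 (S)-3-methyl-3-[3-(2-methyl-1,3-dioxolan-2-yl)propyl]cyclopentan-1-one, via Grignard reagent 3 (not isolated)
Conditions: Mg, THF, 50 °C; then 1, Cu(OTf)2 (3 mol%), chiral imidazolinium salt (NHC precursor, 4 mol%), Et2O, 0 °C; aq. NH4Cl
Reagents that add atoms: none
Why: Copper-catalysed asymmetric conjugate addition of a Grignard reagent to a β-methyl cyclic enone should build the quaternary C10 stereocentre, the chiral NHC–copper complex differentiating the enone faces.

Step 2
Reactants: 4 (S)-3-methyl-3-[3-(2-methyl-1,3-dioxolan-2-yl)propyl]cyclopentan-1-one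
Product: 6 (S)-4,7a-dimethyl-1,2,5,6,7,7a-hexahydro-3H-inden-3-one, via diketone 5 (not isolated)
Conditions: 2 M HCl, THF, rt; then KOH, MeOH, 65 °C
Reagents that add atoms: none
Why: Acid frees the methyl ketone and base closes ring A by intramolecular aldol condensation (C5 enolate onto C4); the competing aldol onto the ring ketone would need a bridgehead alkene to dehydrate and stays reversible.

Step 3
Reactants: 6 (S)-4,7a-dimethyl-1,2,5,6,7,7a-hexahydro-3H-inden-3-one
Product: 8 (3aS,7aS)-3a,7,7-trimethyloctahydro-1H-inden-1-one, via silyl enol ether 7 (not isolated)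
Conditions: MeMgBr, CuBr·SMe2 (10 mol%), TMSCl, THF, −40 → 0 °C; 1 M HCl; then NaOMe, MeOH, rt
Reagents that add atoms: methylmagnesium bromide, C[Mg]Br
Why: Copper-catalysed 1,4-addition of methyl to the s-cis alkylidene cyclopentanone installs the C4 gem-dimethyl group, and base equilibration at C5 should give the more stable cis-hydrindanone (C5 is re-set after the key step).

Step 4
Reactants: 8 (3aS,7aS)-3a,7,7-trimethyloctahydro-1H-inden-1-one
Product: 9 (3aS,7aS)-3a,7,7-trimethyl-2-methylideneoctahydro-1H-inden-1-one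
Conditions: (CH2O)n, N-methylanilinium trifluoroacetate, THF, 65 °C
Reagents that add atoms: formaldehyde (as paraformaldehyde), C=O
Why: α-Methylenation (Mannich reaction and elimination) can only be completed at the C8 methylene, since C5 carries a single hydrogen between two quaternary carbons.

Step 5
Reactants: 9 (3aS,7aS)-3a,7,7-trimethyl-2-methylideneoctahydro-1H-inden-1-one
Product: 10 (3aS,7aS)-2,3a,7,7-tetramethyl-3a,4,5,6,7,7a-hexahydro-1H-inden-1-one
Conditions: RhCl3·3H2O (5 mol%), EtOH, 80 °C
Reagents that add atoms: none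
Why: Rhodium hydride catalysed exo-to-endo alkene isomerisation should give the thermodynamically favoured 2-methylcyclopentenone (C8=C9).

Step 6
Reactants: 10 (3aS,7aS)-2,3a,7,7-tetramethyl-3a,4,5,6,7,7a-hexahydro-1H-inden-1-one; 11 2-(2-bromoethyl)-2-methyl-1,3-dioxolane
Product: 13 cis-fused trimethylsilyl enol ether [C6(OTMS)=C8(Me)] with the 2-(2-methyl-1,3-dioxolan-2-yl)ethyl chain on C9 cis to the C10 methyl, via Grignard reagent 12 (not isolated)
Conditions: Mg, THF, rt; then 10, CuBr·SMe2 (20 mol%), TMSCl, THF, −78 → −40 °C; Et3N, pentane work-up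
Reagents that add atoms: chlorotrimethylsilane, C[Si](C)(C)Cl
Why: TMSCl-accelerated copper-catalysed conjugate addition should occur on the convex face of the cis-fused enone, anti to ring A carbons C1 and C4, placing the C9 chain cis to the C10 methyl; silylation fixes the enolate regiospecifically.

Step 7
Reactants: 13 cis-fused trimethylsilyl enol ether
Product: 14 cyclopropyl silyl ether (C7 methylene bridging C6 and C8, OTMS on C6, methyl on C8, ketal chain on C9)
Conditions: Et2Zn, CH2I2, CH2Cl2, 0 °C → rt
Reagents that add atoms: diiodomethane, ICI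
Why: Simmons–Smith cyclopropanation of the electron-rich silyl enol ether; the two new stereocentres (C6, C8) are erased in step 10, so the face of attack (drawn anti to ring A) is irrelevant.

Step 8
Reactants: 14 cyclopropyl silyl ether
Product: 15 cyclopropanol methyl ketone (free C6–OH, 3-oxobutyl chain on C9)
Conditions: PPTS, acetone/H2O (10:1), 40 °C
Reagents that add atoms: water, O
Why: Mild acid-catalysed ketal hydrolysis frees the methyl ketone and cleaves the labile tertiary TMS ether without protonolysis of the cyclopropanol.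

Step 9
Reactants: 15 cyclopropanol methyl ketone
Product: 17 cyclopropanol with 3-(tert-butyldimethylsilyloxy)but-3-enyl chain on C9, via dilithium salt 16 (not isolated)
Conditions: LDA (2.2 equiv), THF, −78 °C; TBSCl (1.1 equiv), DMPU, −78 °C; cold aq. NaHCO3
Reagents that add atoms: tert-butyldimethylsilyl chloride, CC(C)(C)[Si](C)(C)Cl
Why: Kinetic deprotonation of the methyl ketone at its methyl group and O-silylation of the enolate should give the terminal silyl enol ether, the hindered tertiary lithium cyclopropoxide being silylated far more slowly.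

Step 10
Reactants: 17 cyclopropanol with 3-(tert-butyldimethylsilyloxy)but-3-enyl chain on C9
Product: 19 tricyclic 6,13-dione (trans-anti-trans; H-5 and H-9 on one face, 8-Me and 10-Me on the other), via cis-fused dione 18 (not isolated)
Conditions: Mn(pic)3 (pic = pyridine-2-carboxylate, 2.5 equiv), DMF, 0 °C → rt; then NaOMe, MeOH, 40 °C
Reagents that add atoms: none
Why: Ligand exchange gives a manganese cyclopropoxide that is oxidised by one electron to the cyclopropyloxy radical, whose β-scission (either cyclopropane bond, the two radicals interconverting by the Dowd–Beckwith acyl shift) funnels to the tertiary C8 radical of the ring-enlarged cyclohexanone, so ring B arises from the five-membered ring by one-carbon ring expansion with C7 inserted between C6 and C8. The C8 radical then adds to the unsubstituted terminus (C14) of the silyl enol ether in a 6-endo-trig closure that forms ring C and the quaternary C8, and the resulting α-silyloxy radical at C13 is oxidised by a second equivalent of the trivalent manganese reagent to the ketone. The closest known reaction type is the Mn(pic)3 oxidation of bicyclic cyclopropanols to ring-enlarged β-keto radicals and their addition to silyl enol ethers to give 1,5-diketones, used here intramolecularly. C8 should be set by attack of the equatorial C9 tether on the radical face opposite to the axial C10 methyl through a chair-like transition state, giving the trans B/C fusion with axial C8 methyl as in radical polyene cyclisations. The step needs 6-endo over 5-exo closure, secured because 5-exo attack would join two fully substituted carbons and leave an unstabilised primary radical, and it needs the ring B conformer with equatorial tether, favoured because the alternative places the C10 and C4 methyls syn-diaxial on ring A. Sodium methoxide finally epimerises C5, now α to the C6 ketone, to the more stable trans A/B fusion.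

Step 11
Reactants: 20 4,4-dimethoxycyclohexa-2,5-dien-1-one
Product: 21 (R)-4,4-dimethoxy-5-methylcyclohex-2-en-1-one
Conditions: Me2Zn, Cu(OTf)2 (2 mol%), BINOL-derived phosphoramidite (4 mol%), toluene, −25 °C
Reagents that add atoms: dimethylzinc, C[Zn]C
Why: Copper/phosphoramidite-catalysed asymmetric conjugate addition desymmetrises the quinone monoketal; the C2′ methyl centre only ensures single diastereomers later and is re-equilibrated in step 21.

Step 12
Reactants: 21 (R)-4,4-dimethoxy-5-methylcyclohex-2-en-1-one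
Product: 22 (R)-2-iodo-4,4-dimethoxy-5-methylcyclohex-2-en-1-one
Conditions: I2, pyridine, CH2Cl2, 0 °C → rt
Reagents that add atoms: iodine, II
Why: α-Iodination of the enone by pyridine addition, iodination and elimination (Baylis–Hillman type sequence).

Step 13
Reactants: 22 (R)-2-iodo-4,4-dimethoxy-5-methylcyclohex-2-en-1-one
Product: 23 (1S,5R)-2-iodo-4,4-dimethoxy-5-methylcyclohex-2-en-1-ol
Conditions: (R)-2-methyl-CBS-oxazaborolidine (20 mol%), BH3·SMe2, THF, −30 °C; MeOH
Reagents that add atoms: none
Why: Corey–Bakshi–Shibata reduction in which the iodoalkene acts as the large group, so the (R)-catalyst should give the (S)-carbinol that becomes C4′.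

Step 14
Reactants: 23 (1S,5R)-2-iodo-4,4-dimethoxy-5-methylcyclohex-2-en-1-ol
Product: 24 tert-butyl{[(1S,5R)-2-iodo-4,4-dimethoxy-5-methylcyclohex-2-en-1-yl]oxy}dimethylsilane
Conditions: TBSCl, imidazole, DMF, rt
Reagents that add atoms: tert-butyldimethylsilyl chloride, CC(C)(C)[Si](C)(C)Cl
Why: Standard silylation; the bulky silyl ether later shields one face of the ring.

Step 15
Reactants: 24 tert-butyl{[(1S,5R)-2-iodo-4,4-dimethoxy-5-methylcyclohex-2-en-1-yl]oxy}dimethylsilane; 19 tricyclic 6,13-dione
Product: 26 tertiary allylic alcohol (C6 ketone retained; axial OH on C13; C13 bonded to C5′ of the 4′-silyloxy-1′,1′-dimethoxy-2′-methylcyclohex-5′-ene ring), via alkenyllithium 25 (not isolated)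
Conditions: t-BuLi (2.1 equiv), Et2O, −78 °C; then 19, THF, −78 °C; H2O
Reagents that add atoms: none
Why: Iodine–lithium exchange gives an alkenyllithium that cannot β-eliminate (it would form a cyclic allene) and adds to the unhindered C13 ketone, not to the C6 ketone shielded by three syn-axial methyls; equatorial attack anti to the axial C8 methyl sets C13 with axial oxygen.

Step 16
Reactants: 26 tertiary allylic alcohol
Product: 27 saturated tertiary alcohol (H on C5′; C13 cis to the C4′ silyl ether)
Conditions: H2 (5 bar), [Ir(cod)(PCy3)(py)]PF6 (10 mol%), CH2Cl2, rt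
Reagents that add atoms: none
Why: Hydroxyl-directed iridium-catalysed hydrogenation of the trisubstituted alkene should deliver hydrogen to the face opposite the pseudo-axial silyloxy group, setting C5′.

Step 17
Reactants: 27 saturated tertiary alcohol
Product: 28 C6 axial alcohol (diol)
Conditions: LiAlH4, THF, 0 °C → rt
Reagents that add atoms: none
Why: Hydride attacks the C6 ketone from the face opposite the syn-axial methyls on C4, C8 and C10 and should give the axial alcohol.

Step 18
Reactants: 28 C6 axial alcohol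
Product: 29 C6 acetate
Conditions: Ac2O, DMAP, Et3N, CH2Cl2, 40 °C
Reagents that add atoms: acetic anhydride, CC(=O)OC(C)=O
Why: DMAP-catalysed acylation of the secondary alcohol; the tertiary C13 hydroxyl is not acylated under these conditions.

Step 19
Reactants: 29 C6 acetate
Product: 30 keto diol acetate (C1′ ketone, free C4′–OH and C13–OH)
Conditions: 48% aq. HF, MeCN, 0 °C → rt
Reagents that add atoms: water, O
Why: Aqueous HF cleaves the secondary silyl ether and hydrolyses the dimethyl ketal while the acetate survives.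

Step 20
Reactants: 30 keto diol acetate
Product: 31 tris(trimethylsilyl) derivative [C1′(OTMS)=C2′(Me) enol ether, TMS ethers on C4′–O and C13–O]
Conditions: TMSOTf, Et3N, CH2Cl2, 0 °C → rt
Reagents that add atoms: trimethylsilyl trifluoromethanesulfonate, C[Si](C)(C)OS(=O)(=O)C(F)(F)F
Why: Silylation of both hydroxyls and thermodynamic enol silylation toward the methyl-bearing C2′, the C6′ side being disfavoured by the adjacent carbon that carries the quaternary C13.

Step 21
Reactants: 31 tris(trimethylsilyl) derivative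
Product: 34 target CNP0188572.2, via silylated enone 32 (not isolated), via dihydroxy enone 33 (not isolated)
Conditions: Pd(OAc)2 (1.1 equiv), MeCN, rt; then HF·pyridine, THF, 0 °C; then DBU, CH2Cl2, rt
Reagents that add atoms: none
Why: Saegusa–Ito oxidation gives the 2-methylcyclohexenone; after desilylation the tertiary C13 hydroxyl should add 5-exo to C3′ (oxa-Michael) to close the 6-oxabicyclo[3.2.1]octanone, and the C2′ methyl equilibrates to the equatorial position cis to the ether bridge.

**Compound list**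

1 | 3-methylcyclopent-2-en-1-one | CC1=CC(=O)CC1 | starting material
2 | 2-(3-chloropropyl)-2-methyl-1,3-dioxolane | CC1(CCCCl)OCCO1 | starting material
3 | [3-(2-methyl-1,3-dioxolan-2-yl)propyl]magnesium chloride | CC1(CCC[Mg]Cl)OCCO1 | intermediate
4 | (S)-3-methyl-3-[3-(2-methyl-1,3-dioxolan-2-yl)propyl]cyclopentan-1-one | O=C1C[C@@](C)(CCCC2(C)OCCO2)CC1 | intermediate
5 | (S)-3-methyl-3-(4-oxopentyl)cyclopentan-1-one | O=C1C[C@@](C)(CCCC(C)=O)CC1 | intermediate
6 | (S)-4,7a-dimethyl-1,2,5,6,7,7a-hexahydro-3H-inden-3-one | CC1=C2C(=O)CC[C@]2(C)CCC1 | intermediate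
7 | (S)-trimethyl[(4,4,7a-trimethyl-2,4,5,6,7,7a-hexahydro-1H-inden-3-yl)oxy]silane | C[Si](C)(C)OC1=C2C(C)(C)CCC[C@@]2(C)CC1 | intermediate
8 | (3aS,7aS)-3a,7,7-trimethyloctahydro-1H-inden-1-one (cis-fused) | O=C1CC[C@]2(C)CCCC(C)(C)[C@H]12 | intermediate
9 | (3aS,7aS)-3a,7,7-trimethyl-2-methylideneoctahydro-1H-inden-1-one | C=C1C[C@]2(C)CCCC(C)(C)[C@@H]2C1=O | intermediate
10 | (3aS,7aS)-2,3a,7,7-tetramethyl-3a,4,5,6,7,7a-hexahydro-1H-inden-1-one | CC1=C[C@]2(C)CCCC(C)(C)[C@@H]2C1=O | intermediate
11 | 2-(2-bromoethyl)-2-methyl-1,3-dioxolane | CC1(CCBr)OCCO1 | starting material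
12 | [2-(2-methyl-1,3-dioxolan-2-yl)ethyl]magnesium bromide | CC1(CC[Mg]Br)OCCO1 | intermediate
13 | cis-fused trimethylsilyl enol ether [C6(OTMS)=C8(Me)], ketal chain on C9 cis to the C10 methyl | C[Si](C)(C)OC1=C(C)[C@@H](CCC3(C)OCCO3)[C@]2(C)CCCC(C)(C)[C@H]12 | intermediate
14 | cyclopropyl silyl ether (C7 bridging C6 and C8, OTMS on C6, ketal chain on C9) | C[Si](C)(C)O[C@]12C[C@@]1(C)[C@@H](CCC3(C)OCCO3)[C@]1(C)CCCC(C)(C)[C@H]21 | intermediate
15 | cyclopropanol methyl ketone (free C6–OH, 3-oxobutyl chain on C9) | O[C@]12C[C@@]1(C)[C@@H](CCC(C)=O)[C@]1(C)CCCC(C)(C)[C@H]21 | intermediate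
16 | dilithium salt of 15 (C6 alkoxide and terminal enolate) | [Li]O[C@]12C[C@@]1(C)[C@@H](CCC(=C)O[Li])[C@]1(C)CCCC(C)(C)[C@H]21 | intermediate
17 | cyclopropanol with 3-(tert-butyldimethylsilyloxy)but-3-enyl chain on C9 | O[C@]12C[C@@]1(C)[C@@H](CCC(=C)O[Si](C)(C)C(C)(C)C)[C@]1(C)CCCC(C)(C)[C@H]21 | intermediate
18 | cis-A/B tricyclic 6,13-dione (C5 epimer of 19) | O=C1C[C@]2(C)CC(=O)CC[C@H]2[C@]2(C)CCCC(C)(C)[C@H]12 | intermediate
19 | trans-anti-trans tricyclic 6,13-dione (4,4,8,10-tetramethyl; H-5 and H-9 on one face, 8-Me and 10-Me on the other) | O=C1C[C@]2(C)CC(=O)CC[C@H]2[C@]2(C)CCCC(C)(C)[C@@H]12 | intermediate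
20 | 4,4-dimethoxycyclohexa-2,5-dien-1-one | COC1(OC)C=CC(=O)C=C1 | starting material
21 | (R)-4,4-dimethoxy-5-methylcyclohex-2-en-1-one | O=C1C=CC(OC)(OC)[C@H](C)C1 | intermediate
22 | (R)-2-iodo-4,4-dimethoxy-5-methylcyclohex-2-en-1-one | O=C1C(I)=CC(OC)(OC)[C@H](C)C1 | intermediate
23 | (1S,5R)-2-iodo-4,4-dimethoxy-5-methylcyclohex-2-en-1-ol | O[C@@H]1C(I)=CC(OC)(OC)[C@H](C)C1 | intermediate
24 | tert-butyl{[(1S,5R)-2-iodo-4,4-dimethoxy-5-methylcyclohex-2-en-1-yl]oxy}dimethylsilane | CC(C)(C)[Si](C)(C)O[C@@H]1C(I)=CC(OC)(OC)[C@H](C)C1 | intermediate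
25 | alkenyllithium from 24 (Li in place of I) | CC(C)(C)[Si](C)(C)O[C@@H]1C([Li])=CC(OC)(OC)[C@H](C)C1 | intermediate
26 | tertiary allylic alcohol (C6 ketone, axial C13–OH, C5′=C6′ alkene, C1′ dimethyl ketal, C4′–OTBS) | O=C1C[C@]2(C)C[C@](O)(C3=CC(OC)(OC)[C@H](C)C[C@@H]3O[Si](C)(C)C(C)(C)C)CC[C@H]2[C@]2(C)CCCC(C)(C)[C@@H]12 | intermediate
27 | saturated tertiary alcohol (C5′–H; C13 cis to C4′–OTBS) | O=C1C[C@]2(C)C[C@](O)([C@@H]3CC(OC)(OC)[C@H](C)C[C@@H]3O[Si](C)(C)C(C)(C)C)CC[C@H]2[C@]2(C)CCCC(C)(C)[C@@H]12 | intermediate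
28 | C6 axial alcohol | O[C@H]1C[C@]2(C)C[C@](O)([C@@H]3CC(OC)(OC)[C@H](C)C[C@@H]3O[Si](C)(C)C(C)(C)C)CC[C@H]2[C@]2(C)CCCC(C)(C)[C@@H]12 | intermediate
29 | C6 acetate | CC(=O)O[C@H]1C[C@]2(C)C[C@](O)([C@@H]3CC(OC)(OC)[C@H](C)C[C@@H]3O[Si](C)(C)C(C)(C)C)CC[C@H]2[C@]2(C)CCCC(C)(C)[C@@H]12 | intermediate
30 | keto diol acetate (C1′ ketone, C4′–OH, C13–OH) | CC(=O)O[C@H]1C[C@]2(C)C[C@](O)([C@@H]3CC(=O)[C@H](C)C[C@@H]3O)CC[C@H]2[C@]2(C)CCCC(C)(C)[C@@H]12 | intermediate
31 | tris(trimethylsilyl) derivative [C1′(OTMS)=C2′ enol ether, C4′–OTMS, C13–OTMS] | CC(=O)O[C@H]1C[C@]2(C)C[C@](O[Si](C)(C)C)([C@@H]3CC(O[Si](C)(C)C)=C(C)C[C@@H]3O[Si](C)(C)C)CC[C@H]2[C@]2(C)CCCC(C)(C)[C@@H]12 | intermediate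
32 | silylated enone (C1′ ketone, C2′=C3′ alkene, two TMS ethers) | CC(=O)O[C@H]1C[C@]2(C)C[C@](O[Si](C)(C)C)([C@@H]3CC(=O)C(C)=C[C@@H]3O[Si](C)(C)C)CC[C@H]2[C@]2(C)CCCC(C)(C)[C@@H]12 | intermediate
33 | dihydroxy enone | CC(=O)O[C@H]1C[C@]2(C)C[C@](O)([C@@H]3CC(=O)C(C)=C[C@@H]3O)CC[C@H]2[C@]2(C)CCCC(C)(C)[C@@H]12 | intermediate
34 | CNP0188572.2 | CC(=O)O[C@H]1C[C@]2(C)C[C@]3(CC[C@H]2[C@]2(C)CCCC(C)(C)[C@@H]12)O[C@@H]1[C@H](O)[C@H]3CC(=O)[C@@H]1C | target

**Step count**

Total steps: 21. Longest linear sequence: 17 (steps 1–10, then 15–21); steps 11–14 prepare the second fragment.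

**Steps most likely to fail and fallbacks**

1. Step 10. The tertiary C8 radical may be oxidised or quenched before the slow 6-endo addition to the electron-rich enol ether, or ring C may close from the wrong ring B conformer, which would erode facial selectivity at C8. The fallback separates ring expansion from ring C closure. It sets out from 14: FeCl3 in DMF (Saegusa–Ito ring expansion of the silyloxycyclopropane) should give the ring-enlarged β-chloro ketone F1. NaOAc in MeOH eliminates HCl and equilibrates C5, giving the trans-fused 8-methyl enone F2 (C6 ketone, C7=C8). PPTS in wet acetone frees the methyl ketone F3, and LDA then TBSCl gives the terminal silyl enol ether F4. An intramolecular Mukaiyama–Michael addition (TiCl4, CH2Cl2, −78 °C) onto C8 from the face opposite the axial C10 methyl closes ring C and returns to the route at 19.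

2. Step 16. The hindered trisubstituted alkene may hydrogenate slowly or with poor facial selectivity at C5′, or an allylic C–O bond may be hydrogenolysed. The fallback replaces alkene hydrogenation by 1,4-reduction of an enone. It sets out from 26: LiAlH4 gives the C6 alcohol F5 and Ac2O/DMAP the acetate F6. PPTS in wet acetone converts the ketal into the β-substituted enone F7. Conjugate reduction with [(Ph3P)CuH]6, hydride adding to C5′ anti to the C4′ silyloxy group, gives the silyloxy ketone F8. Aqueous HF in MeCN then removes the silyl group and returns to the route at 30.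

3. Step 1. Enantioselectivity may be insufficient when a functionalised Grignard reagent builds a quaternary centre on a five-membered enone. The fallback exchanges the roles of the two C10 substituents. It sets out from 2 via 3: addition of 3 to 3-ethoxycyclopent-2-en-1-one F9 with mild acid work-up (Stork–Danheiser transposition) gives 3-[3-(2-methyl-1,3-dioxolan-2-yl)propyl]cyclopent-2-en-1-one F10. Copper-catalysed asymmetric conjugate addition of Me3Al (Cu(OTf)2, chiral NHC ligand) then delivers the methyl group and returns to the route at 4.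

**Further compounds**

F1 | step 10 | ring-enlarged β-chloro ketone (cis-fused, C8–Cl, ketal chain on C9) | O=C1CC(C)(Cl)[C@@H](CCC3(C)OCCO3)[C@]2(C)CCCC(C)(C)[C@H]12
F2 | step 10 | trans-fused 8-methyl enone (C6 ketone, C7=C8, ketal chain on C9) | O=C1C=C(C)[C@@H](CCC3(C)OCCO3)[C@]2(C)CCCC(C)(C)[C@@H]12
F3 | step 10 | trans-fused enone with 3-oxobutyl chain on C9 | O=C1C=C(C)[C@@H](CCC(C)=O)[C@]2(C)CCCC(C)(C)[C@@H]12
F4 | step 10 | trans-fused enone with 3-(tert-butyldimethylsilyloxy)but-3-enyl chain on C9 | O=C1C=C(C)[C@@H](CCC(=C)O[Si](C)(C)C(C)(C)C)[C@]2(C)CCCC(C)(C)[C@@H]12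
F5 | step 16 | C6 axial alcohol of 26 (alkene retained) | O[C@H]1C[C@]2(C)C[C@](O)(C3=CC(OC)(OC)[C@H](C)C[C@@H]3O[Si](C)(C)C(C)(C)C)CC[C@H]2[C@]2(C)CCCC(C)(C)[C@@H]12
F6 | step 16 | C6 acetate of F5 | CC(=O)O[C@H]1C[C@]2(C)C[C@](O)(C3=CC(OC)(OC)[C@H](C)C[C@@H]3O[Si](C)(C)C(C)(C)C)CC[C@H]2[C@]2(C)CCCC(C)(C)[C@@H]12
F7 | step 16 | enone (C1′ ketone, C5′=C6′, C4′–OTBS) | CC(=O)O[C@H]1C[C@]2(C)C[C@](O)(C3=CC(=O)[C@H](C)C[C@@H]3O[Si](C)(C)C(C)(C)C)CC[C@H]2[C@]2(C)CCCC(C)(C)[C@@H]12
F8 | step 16 | saturated C1′ ketone with C4′–OTBS | CC(=O)O[C@H]1C[C@]2(C)C[C@](O)([C@@H]3CC(=O)[C@H](C)C[C@@H]3O[Si](C)(C)C(C)(C)C)CC[C@H]2[C@]2(C)CCCC(C)(C)[C@@H]12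
F9 | step 1 | 3-ethoxycyclopent-2-en-1-one | CCOC1=CC(=O)CC1
F10 | step 1 | 3-[3-(2-methyl-1,3-dioxolan-2-yl)propyl]cyclopent-2-en-1-one | O=C1C=C(CCCC2(C)OCCO2)CC1
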